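The C3–C1' biaryl bond is cut last (Suzuki–Miyaura): 3-iodochromone 16 (rings A and C, prenyl already at C8, two MOM ethers) plus chromenyl boronate 9 (ring B fused to pyran ring D, one TIPS ether).
Ring D is cut through two bonds at once, C4–C4a and C2–C3 (2H-chromene numbering of the B/D fragment): aryl isopropenyl ether 4, which already holds the CMe2 carbon on oxygen, plus ethyl vinyl ether 5 as the C3–C4 unit; ethanol is lost in the same pot.
Enabling feature: ether oxygen O1 of ring D sits on ring B between C8 (blocked: bromine now, the isoflavone bond later) and C4a–H, the one carbon flanked by both ring-B oxygens; with the acetone-level carbon C2 on O1, the unit C4a=C8a–O1(+)=C2 is a cationic 2-oxadiene that takes up an enol ether in a formal [4+2].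
Ring C is closed on C-prenylated phloroacetophenone: the hydroxyl beside the prenyl group is left free (13), so enaminone formation and iodine-induced cyclisation fix the prenyl group at C8.
Ring order: ring D onto ring B (step 3), ring C onto ring A (step 8), B–C coupling (step 9), deprotection (step 10).

Key step: step 3

Remark: the target has no stereocentre. Ring A is the phloroglucinol-derived benzo ring, ring C the pyranone, ring B the resorcinol-derived aryl ring, ring D the 2,2-dimethylpyran. The atoms of the B/D fragment are numbered as in 2H-chromene 8 (O1, C2, C3, C4, C4a, C5–C8, C8a), also in its precursors.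

Step 1
Reactants: 1 4-bromoresorcinol (4-bromobenzene-1,3-diol)
Product: 2 2-bromo-5-[(triisopropylsilyl)oxy]phenol
Conditions: TIPSCl (1.0 equiv), imidazole, CH2Cl2, −20 °C to 0 °C
Reagents that add atoms: triisopropylsilyl chloride, CC(C)[Si](Cl)(C(C)C)C(C)C
Why: Silylation of a phenol with a bulky silyl chloride should take the unhindered hydroxyl para to bromine and leave the hydroxyl ortho to bromine free; a minor regioisomer, if formed, would be removed by chromatography.

Step 2
Reactants: 2 2-bromo-5-[(triisopropylsilyl)oxy]phenol; 3 isopropenylboronic acid pinacol ester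
Product: 4 1-bromo-2-(prop-1-en-2-yloxy)-4-[(triisopropylsilyl)oxy]benzene
Conditions: Cu(OAc)2 (20 mol %), pyridine, 4 Å molecular sieves, CH2Cl2, O2 (1 atm), rt
Reagents that add atoms: none
Why: Chan–Lam oxidative C–O coupling of a phenol with an alkenylboronate is a known route to aryl enol ethers, tolerates ortho-halogen, and spares the aryl bromide because no zerovalent metal is present.

Step 3
Reactants: 4 1-bromo-2-(prop-1-en-2-yloxy)-4-[(triisopropylsilyl)oxy]benzene; 5 ethyl vinyl ether
Product: 8 8-bromo-2,2-dimethyl-5-[(triisopropylsilyl)oxy]-2H-chromene, via alpha-chloro ether 6 (not isolated), via 4-ethoxychroman 7 (not isolated)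
Conditions: HCl (1.0 equiv, 2 M in Et2O), CH2Cl2, −78 °C; then 5 (1.5 equiv, slow addition) and SnCl4 (0.5 equiv), −78 °C; then 0 °C; quench with Et3N
Reagents that add atoms: none
Why: Proposed new method: HCl adds to the aryl enol ether to give alpha-chloro ether 6, SnCl4 ionises it to the O-aryl oxocarbenium ion (the cationic 2-oxadiene C4a=C8a–O1(+)=C2), the CH2 terminus of 5 attacks C2 (Prins-type step, new C2–C3 bond), the ethoxycarbenium ion so formed is captured by C4a (Friedel–Crafts step, new C4–C4a bond) to give 7, and on warming the acid ionises the doubly oxygen-stabilised benzylic C4–OEt bond so that ethanol is lost (E1) and the C3=C4 alkene appears. The closest known reaction type is the oxa-Povarov reaction of O-aryl oxocarbenium ions with alkenes, together with the Povarov reaction of N-aryl iminium ions with vinyl ethers, in which the 4-alkoxy group is likewise eliminated under acid; not yet shown is the combination of a ketone-derived O-aryl oxocarbenium ion, an enol ether as the two-carbon partner and elimination in the same pot. Ring D is closed as a formal inverse-electron-demand [4+2] annulation that is stepwise, its ring-closing event being a 6-exo-trig Friedel–Crafts attack of the arene on the ethoxycarbenium carbon. The only new stereocentre, C4 of 7, forms as a racemate and is destroyed by the elimination, so nothing has to be controlled. The step needs chemoselectivity (the aryl oxocarbenium ion as the only electrophile, 5 as the only nucleophile) and regioselectivity: the first should follow from converting 4 fully into 6 before SnCl4 and 5 are added, so that neither free acid nor free aryl enol ether is present, and the second is built into the substrate, because the other ortho carbon (C8) carries bromine and C4a is activated by both ring oxygens. Ring closure is intramolecular and should outrun chain growth of 5, which is kept at low concentration by slow addition.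

Step 4
Reactants: 8 8-bromo-2,2-dimethyl-5-[(triisopropylsilyl)oxy]-2H-chromene
Product: 9 2-{2,2-dimethyl-5-[(triisopropylsilyl)oxy]-2H-chromen-8-yl}-4,4,5,5-tetramethyl-1,3,2-dioxaborolane
Conditions: B2pin2, Pd(dppf)Cl2 (5 mol %), KOAc, 1,4-dioxane, 85 °C
Reagents that add atoms: bis(pinacolato)diboron, CC1(C)OB(OC1(C)C)B1OC(C)(C)C(C)(C)O1
Why: Miyaura borylation of an aryl bromide; the weak base KOAc should suppress biaryl homocoupling, and the silyl ether and the chromene alkene are inert under these conditions.

Step 5
Reactants: 10 2,4,6-trihydroxyacetophenone; 11 prenyl bromide (1-bromo-3-methylbut-2-ene)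
Product: 12 1-[2,4,6-trihydroxy-3-(3-methylbut-2-en-1-yl)phenyl]ethan-1-one
Conditions: DBU, THF, 0 °C to rt
Reagents that add atoms: none
Why: C-alkylation of the phloroglucinol-type phenoxide by an allylic bromide; the two free ring carbons of 10 are equivalent, so mono-C-prenylation can give only one regioisomer, and O-prenyl or doubly prenylated by-products would be separated.

Step 6
Reactants: 12 1-[2,4,6-trihydroxy-3-(3-methylbut-2-en-1-yl)phenyl]ethan-1-one
Product: 13 1-[2-hydroxy-4,6-bis(methoxymethoxy)-3-(3-methylbut-2-en-1-yl)phenyl]ethan-1-one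
Conditions: MOMCl (2.2 equiv), i-Pr2NEt, CH2Cl2, 0 °C to rt
Reagents that add atoms: chloromethyl methyl ether, COCCl
Why: Williamson-type acetalisation should take the para hydroxyl and the unhindered ortho hydroxyl, while the hydroxyl between acetyl and prenyl stays free because it is both crowded and hydrogen-bonded to the ketone; this hydroxyl later becomes O1 and so places the prenyl group at C8.

Step 7
Reactants: 13 1-[2-hydroxy-4,6-bis(methoxymethoxy)-3-(3-methylbut-2-en-1-yl)phenyl]ethan-1-one; 14 N,N-dimethylformamide dimethyl acetal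
Product: 15 (2E)-3-(dimethylamino)-1-[2-hydroxy-4,6-bis(methoxymethoxy)-3-(3-methylbut-2-en-1-yl)phenyl]prop-2-en-1-one
Conditions: 14 (3 equiv), toluene, 90 °C
Reagents that add atoms: none
Why: Condensation of a methyl ketone with an amide acetal gives the push–pull enaminone, expected as the more stable E isomer (the geometry is lost again in step 8).

Step 8
Reactants: 15 (2E)-3-(dimethylamino)-1-[2-hydroxy-4,6-bis(methoxymethoxy)-3-(3-methylbut-2-en-1-yl)phenyl]prop-2-en-1-one
Product: 16 3-iodo-5,7-bis(methoxymethoxy)-8-(3-methylbut-2-en-1-yl)-4H-chromen-4-one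
Conditions: I2 (1.05 equiv), pyridine (1 equiv), CHCl3, 0 °C to rt
Reagents that add atoms: iodine, II
Why: Iodine-induced cyclisation of a 2-hydroxyaryl enaminone (alpha-iodination, attack of the phenol on the iminium carbon, loss of dimethylamine) is the standard route to 3-iodochromones, and the enaminone carbon should be far more nucleophilic toward iodine than the prenyl alkene.

Step 9
Reactants: 16 3-iodo-5,7-bis(methoxymethoxy)-8-(3-methylbut-2-en-1-yl)-4H-chromen-4-one; 9 2-{2,2-dimethyl-5-[(triisopropylsilyl)oxy]-2H-chromen-8-yl}-4,4,5,5-tetramethyl-1,3,2-dioxaborolane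
Product: 17 3-{2,2-dimethyl-5-[(triisopropylsilyl)oxy]-2H-chromen-8-yl}-5,7-bis(methoxymethoxy)-8-(3-methylbut-2-en-1-yl)-4H-chromen-4-one
Conditions: Pd(dppf)Cl2 (5 mol %), K2CO3, 1,4-dioxane/H2O (5:1), 80 °C
Reagents that add atoms: none
Why: Suzuki–Miyaura coupling of a 3-iodochromone with an arylboronate is the established isoflavone-forming C3–C1' bond construction; the mild carbonate base should spare the pyranone ring and the TIPS ether.

Step 10
Reactants: 17 3-{2,2-dimethyl-5-[(triisopropylsilyl)oxy]-2H-chromen-8-yl}-5,7-bis(methoxymethoxy)-8-(3-methylbut-2-en-1-yl)-4H-chromen-4-one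
Product: 19 3-(5-hydroxy-2,2-dimethyl-2H-chromen-8-yl)-5,7-dihydroxy-8-(3-methylbut-2-en-1-yl)-4H-chromen-4-one, via bis-MOM phenol 18 (not isolated)
Conditions: TBAF (1.1 equiv), THF, 0 °C; then MeOH, 3 M aq. HCl, 45 °C
Reagents that add atoms: none
Why: Fluoride cleaves the aryl silyl ether, and acid-catalysed acetal exchange with methanol then removes both MOM groups; dilute acid at moderate temperature is the usual way to unmask prenylated polyphenols without cyclising the prenyl group onto the neighbouring hydroxyl.

Compound list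
1 | 4-bromoresorcinol (4-bromobenzene-1,3-diol) | Oc1ccc(Br)c(O)c1 | starting material
2 | 2-bromo-5-[(triisopropylsilyl)oxy]phenol | Oc1cc(O[Si](C(C)C)(C(C)C)C(C)C)ccc1Br | intermediate
3 | isopropenylboronic acid pinacol ester (4,4,5,5-tetramethyl-2-(prop-1-en-2-yl)-1,3,2-dioxaborolane) | CC(=C)B1OC(C)(C)C(C)(C)O1 | starting material
4 | 1-bromo-2-(prop-1-en-2-yloxy)-4-[(triisopropylsilyl)oxy]benzene | CC(=C)Oc1cc(O[Si](C(C)C)(C(C)C)C(C)C)ccc1Br | intermediate
5 | ethyl vinyl ether (ethoxyethene) | CCOC=C | starting material
6 | 1-bromo-2-[(2-chloropropan-2-yl)oxy]-4-[(triisopropylsilyl)oxy]benzene | CC(C)(Cl)Oc1cc(O[Si](C(C)C)(C(C)C)C(C)C)ccc1Br | intermediate (not isolated)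
7 | rac-8-bromo-4-ethoxy-2,2-dimethyl-5-[(triisopropylsilyl)oxy]-3,4-dihydro-2H-chromene | CCOC1CC(C)(C)Oc2c(Br)ccc(O[Si](C(C)C)(C(C)C)C(C)C)c21 | intermediate (not isolated)
8 | 8-bromo-2,2-dimethyl-5-[(triisopropylsilyl)oxy]-2H-chromene | CC1(C)C=Cc2c(O[Si](C(C)C)(C(C)C)C(C)C)ccc(Br)c2O1 | intermediate
9 | 2-{2,2-dimethyl-5-[(triisopropylsilyl)oxy]-2H-chromen-8-yl}-4,4,5,5-tetramethyl-1,3,2-dioxaborolane | CC1(C)C=Cc2c(O[Si](C(C)C)(C(C)C)C(C)C)ccc(B3OC(C)(C)C(C)(C)O3)c2O1 | intermediate
10 | 2,4,6-trihydroxyacetophenone (1-(2,4,6-trihydroxyphenyl)ethan-1-one) | CC(=O)c1c(O)cc(O)cc1O | starting material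
11 | prenyl bromide (1-bromo-3-methylbut-2-ene) | CC(C)=CCBr | starting material
12 | 1-[2,4,6-trihydroxy-3-(3-methylbut-2-en-1-yl)phenyl]ethan-1-one | CC(=O)c1c(O)cc(O)c(CC=C(C)C)c1O | intermediate
13 | 1-[2-hydroxy-4,6-bis(methoxymethoxy)-3-(3-methylbut-2-en-1-yl)phenyl]ethan-1-one | CC(=O)c1c(OCOC)cc(OCOC)c(CC=C(C)C)c1O | intermediate
14 | N,N-dimethylformamide dimethyl acetal | COC(OC)N(C)C | starting material
15 | (2E)-3-(dimethylamino)-1-[2-hydroxy-4,6-bis(methoxymethoxy)-3-(3-methylbut-2-en-1-yl)phenyl]prop-2-en-1-one | CN(C)/C=C/C(=O)c1c(OCOC)cc(OCOC)c(CC=C(C)C)c1O | intermediate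
16 | 3-iodo-5,7-bis(methoxymethoxy)-8-(3-methylbut-2-en-1-yl)-4H-chromen-4-one | CC(C)=CCc1c(OCOC)cc(OCOC)c2c(=O)c(I)coc12 | intermediate
17 | 3-{2,2-dimethyl-5-[(triisopropylsilyl)oxy]-2H-chromen-8-yl}-5,7-bis(methoxymethoxy)-8-(3-methylbut-2-en-1-yl)-4H-chromen-4-one | CC(C)=CCc1c(OCOC)cc(OCOC)c2c(=O)c(-c3ccc(O[Si](C(C)C)(C(C)C)C(C)C)c4c3OC(C)(C)C=C4)coc12 | intermediate
18 | 3-(5-hydroxy-2,2-dimethyl-2H-chromen-8-yl)-5,7-bis(methoxymethoxy)-8-(3-methylbut-2-en-1-yl)-4H-chromen-4-one | CC(C)=CCc1c(OCOC)cc(OCOC)c2c(=O)c(-c3ccc(O)c4c3OC(C)(C)C=C4)coc12 | intermediate (not isolated)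
19 | 3-(5-hydroxy-2,2-dimethyl-2H-chromen-8-yl)-5,7-dihydroxy-8-(3-methylbut-2-en-1-yl)-4H-chromen-4-one | CC(C)=CCc1c(O)cc(O)c2c(=O)c(-c3ccc(O)c4c3OC(C)(C)C=C4)coc12 | target

Total step count: 10.
Longest linear sequence: 6 steps (1 → 2 → 4 → 8 → 9 → 17 → 19; the branch 10 → 12 → 13 → 15 → 16 → 17 → 19 is equally long).

Steps most likely to fail

Step 3 (proposed new method). Three processes could take over: cationic chain growth of the vinyl ether could outrun the ring closure; the oxocarbenium stage could shed the phenol by heterolysis of the O–CMe2 bond; and the acid could dimerise the electron-rich chromene once ethanol has been lost. The fallback uses known chemistry and sets out from 2. Copper-catalysed O-alkylation with 3-chloro-3-methylbut-1-yne (CuCl2 cat., DBU, MeCN, 0 °C) should give 1-bromo-2-[(2-methylbut-3-yn-2-yl)oxy]-4-[(triisopropylsilyl)oxy]benzene F1. Heating F1 in N,N-diethylaniline at about 180 °C should trigger the aryl propargyl Claisen rearrangement to the only free ortho carbon, followed by 1,5-hydrogen shift and oxa-6π electrocyclisation. This comes back to the route at 8.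

Step 8. Electrophilic iodine may add to the prenyl alkene and the neighbouring hydroxyl may close an iodo-ether ring, in competition with alpha-iodination of the enaminone. The fallback avoids electrophilic halogen and sets out from 13 and 8. Pd-catalysed ketone alpha-arylation (Pd2(dba)3, XPhos, excess K3PO4 so that the phenol is carried as its phenoxide, toluene, 90 °C) should give the deoxybenzoin 2-{2,2-dimethyl-5-[(triisopropylsilyl)oxy]-2H-chromen-8-yl}-1-[2-hydroxy-4,6-bis(methoxymethoxy)-3-(3-methylbut-2-en-1-yl)phenyl]ethan-1-one F2. Heating F2 with 14 in toluene inserts the C2 carbon and closes ring C with loss of methanol and dimethylamine. This comes back to the route at 17, and steps 4, 7, 8 and 9 are then not needed.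

Step 2. Transmetalation of the alpha-substituted alkenylboronate to the hindered ortho-bromophenoxide copper centre may be slow, so that protodeboronation and oxidative phenol coupling take over. The fallback sets out from 2. Acetylation (Ac2O, pyridine, DMAP, CH2Cl2) should give 2-bromo-5-[(triisopropylsilyl)oxy]phenyl acetate F3. Carbonyl methylenation of this aryl ester with Cp2TiMe2 (toluene, 65 °C, Petasis olefination) should convert the acetate into the isopropenyl ether. This comes back to the route at 4.

Further compounds
F1 | step 3 | 1-bromo-2-[(2-methylbut-3-yn-2-yl)oxy]-4-[(triisopropylsilyl)oxy]benzene | C#CC(C)(C)Oc1cc(O[Si](C(C)C)(C(C)C)C(C)C)ccc1Br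
F2 | step 8 | 2-{2,2-dimethyl-5-[(triisopropylsilyl)oxy]-2H-chromen-8-yl}-1-[2-hydroxy-4,6-bis(methoxymethoxy)-3-(3-methylbut-2-en-1-yl)phenyl]ethan-1-one | CC(C)=CCc1c(OCOC)cc(OCOC)c(C(=O)Cc2ccc(O[Si](C(C)C)(C(C)C)C(C)C)c3c2OC(C)(C)C=C3)c1O
F3 | step 2 | 2-bromo-5-[(triisopropylsilyl)oxy]phenyl acetate | CC(=O)Oc1cc(O[Si](C(C)C)(C(C)C)C(C)C)ccc1Br
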